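**Retrosynthetic overview**
- Last bond: the CH2 link between the decalin and the acyl‑dimethyl‑cyclohexadienone, by amine‑catalysed reductive Knoevenagel alkylation of a decalin aldehyde.
- The aldehyde comes from a 7(11)‑en‑8‑one diol: enone deconjugation (sets C7), removal of the C8 carbonyl, oxidation of the primary alcohol.
- The enone diol comes from achiral germacrone, formaldehyde and water in one chiral‑Brønsted‑acid step (C1–CH2 and C5–C10 bonds; sets C1, C4, C5, C10).
- Ring order: ten‑membered carbocycle (bought) → rings A and B together by transannular closure → the separately made cyclohexadienone ring is attached last.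

Assumption: germacrone (achiral, CAS 6902‑91‑6) is purchased; atom labels follow eudesmane numbering (C1 carries the CH2 link C1′, C4 the carbinol, C5/C10 the ring fusion, C7 the C3 side chain, C8 lies between C7 and C9); "(S,S)" for the acid catalyst stands for whichever enantiomer a first run shows to give 7 as drawn.

**Step 1**
Reactants: 1 phloroglucinol; 2 3‑methylbutanoyl chloride
Product: 3 1‑(2,4,6‑trihydroxyphenyl)‑3‑methylbutan‑1‑one
Conditions: AlCl3 (3.5 equiv), PhNO2/CH2Cl2, 0 → 40 °C; then 1 M HCl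
Reagents that add atoms: none
Why: Friedel–Crafts C‑acylation of the electron‑rich arene, which stops at the mono‑ketone because the acyl group deactivates the ring; no stereocenter.

**Step 2**
Reactants: 3 1‑(2,4,6‑trihydroxyphenyl)‑3‑methylbutan‑1‑one
Product: 4 3,5‑dihydroxy‑6,6‑dimethyl‑2‑(3‑methylbutanoyl)cyclohexa‑2,4‑dien‑1‑one
Conditions: NaOMe (3 equiv), MeI (2.2 equiv), MeOH, 0 → 25 °C; chromatography from mono‑ and trimethylated material
Reagents that add atoms: iodomethane CI
Why: dearomatising double C‑methylation of the phloroglucinolate (the classical acylfilicinic acid preparation) puts both methyl groups on one ring carbon and leaves one nucleophilic ring CH; no stereocenter.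

**Step 3**
Reactants: 5 germacrone; 6 formaldehyde (used as paraformaldehyde)
Product: 7 (4aS,5S,8S,8aR)‑5‑hydroxy‑8‑(hydroxymethyl)‑5,8a‑dimethyl‑3‑(propan‑2‑ylidene)octahydronaphthalen‑2(1H)‑one
Conditions: (CH2O)n (3 equiv), H2O (1.5 equiv), (S,S)‑IDPi (confined imidodiphosphorimidate Brønsted acid, 3,3′‑bis[3,5‑bis(trifluoromethyl)phenyl]‑BINOL units, N‑triflyl groups; 5 mol %), CHCl3, −20 → 0 °C; NaHCO3 work‑up
Reagents that add atoms: water O
Why: Proposed new method: acid‑activated formaldehyde held in the chiral anion pocket adds to C1 of the strained (E)‑1(10)‑alkene of one of the two rapidly interconverting enantiomeric crossed‑chair conformers of germacrone, the C10 cation is captured across the ring by the (E)‑4,5‑alkene through the chair–chair array (anti addition to both alkenes gives the trans‑decalin, CH2OH equatorial and cis to the C10 methyl, H‑5 trans to it) and water adds to the C4 cation anti to the new C5–C10 bond (equatorial OH, axial methyl), so C1, C4, C5 and C10 are set by the catalyst in one event; closest known reaction types are the IDPi‑catalysed asymmetric Prins reaction of alkenes with paraformaldehyde, IDPi‑catalysed cation–olefin polycyclisation and the acid‑induced transannular cyclisation of germacrone to eudesmanes.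

**Step 4**
Reactants: 7 enone diol (name as in step 3)
Product: 8 (3S,4aS,5S,8S,8aR)‑5‑hydroxy‑8‑(hydroxymethyl)‑5,8a‑dimethyl‑3‑(prop‑1‑en‑2‑yl)octahydronaphthalen‑2(1H)‑one
Conditions: KOtBu (4 equiv), tBuOH/THF, 25 °C, 1 h; inverse quench into AcOH/THF at −78 °C; pH 7 buffer
Reagents that add atoms: none
Why: classical enone deconjugation (thermodynamic γ‑deprotonation to the through‑conjugated dienolate, then kinetic α‑protonation); the proton enters C7 axially on the face away from the axial C10 methyl, leaving the isopropenyl group equatorial, which is also the more stable C7 epimer.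

**Step 5**
Reactants: 8 β,γ‑unsaturated ketone (name as in step 4)
Product: 11 (1S,4S,4aR,7S,8aS)‑4‑(hydroxymethyl)‑1,4a‑dimethyl‑7‑(prop‑1‑en‑2‑yl)decahydronaphthalen‑1‑ol, via tosylhydrazone 9 (not isolated), via N‑alkyl tosylhydrazide 10 (not isolated)
Conditions: TsNHNH2 (1.2 equiv), 4 Å MS, THF, 25 °C; catecholborane (4 equiv), CHCl3, 0 °C; NaOAc·3H2O, 60 °C
Reagents that add atoms: none
Why: Caglioti/Kabalka tosylhydrazone reduction (hydride to C=N, loss of sulfinate, then N2 from the alkyl diazene) turns the C8 carbonyl into CH2 under near‑neutral conditions; the alkene is not allylic to the diazene, so it does not migrate, and no stereocenter is formed or touched.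

**Step 6**
Reactants: 11 diol (name as in step 5)
Product: 12 (1S,4S,4aS,6S,8aS)‑4‑hydroxy‑4,8a‑dimethyl‑6‑(prop‑1‑en‑2‑yl)decahydronaphthalene‑1‑carbaldehyde
Conditions: TEMPO (10 mol %), PhI(OAc)2 (1.1 equiv), CH2Cl2, 25 °C
Reagents that add atoms: none
Why: oxoammonium (TEMPO) oxidation takes the primary alcohol to the aldehyde and leaves the tertiary alcohol and the isopropenyl group alone; the equatorial C1 aldehyde is the favoured epimer.

**Step 7**
Reactants: 12 hydroxy aldehyde (name as in step 6); 4 3,5‑dihydroxy‑6,6‑dimethyl‑2‑(3‑methylbutanoyl)cyclohexa‑2,4‑dien‑1‑one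
Product: 14 target, 3,5‑dihydroxy‑4‑{[(1R,4S,4aS,6S,8aR)‑4‑hydroxy‑4,8a‑dimethyl‑6‑(prop‑1‑en‑2‑yl)decahydronaphthalen‑1‑yl]methyl}‑6,6‑dimethyl‑2‑(3‑methylbutanoyl)cyclohexa‑2,4‑dien‑1‑one, via alkylidene trione 13 (not isolated)
Conditions: L‑proline (20 mol %), Hantzsch ester (diethyl 2,6‑dimethyl‑1,4‑dihydropyridine‑3,5‑dicarboxylate, 1.2 equiv), CH2Cl2/EtOH, 25 °C
Reagents that add atoms: none
Why: three‑component organocatalytic reductive alkylation (Knoevenagel condensation at the single ring CH of 4, then conjugate transfer hydrogenation of the alkylidene trione by the Hantzsch ester) forms the CH2 link; no new stereocenter, C1 keeps its equatorial substituent.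

**Compound list**
1 | phloroglucinol | Oc1cc(O)cc(O)c1 | starting material
2 | 3‑methylbutanoyl chloride | CC(C)CC(=O)Cl | starting material
3 | 1‑(2,4,6‑trihydroxyphenyl)‑3‑methylbutan‑1‑one | CC(C)CC(=O)c1c(O)cc(O)cc1O | intermediate
4 | 3,5‑dihydroxy‑6,6‑dimethyl‑2‑(3‑methylbutanoyl)cyclohexa‑2,4‑dien‑1‑one | CC(C)CC(=O)C1=C(O)C=C(O)C(C)(C)C1=O | intermediate
5 | germacrone, (3E,7E)‑3,7‑dimethyl‑10‑(propan‑2‑ylidene)cyclodeca‑3,7‑dien‑1‑one | C/C1=C\CC(=C(C)C)C(=O)C/C(C)=C/CC1 | starting material
6 | formaldehyde (paraformaldehyde) | C=O | starting material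
7 | (4aS,5S,8S,8aR)‑5‑hydroxy‑8‑(hydroxymethyl)‑5,8a‑dimethyl‑3‑(propan‑2‑ylidene)octahydronaphthalen‑2(1H)‑one; trans‑decalin, CH2OH and both methyls on one face, H‑5 and 4‑OH on the other | CC(C)=C1C(=O)C[C@]2(C)[C@@H](CO)CC[C@](C)(O)[C@H]2C1 | intermediate
8 | (3S,4aS,5S,8S,8aR)‑5‑hydroxy‑8‑(hydroxymethyl)‑5,8a‑dimethyl‑3‑(prop‑1‑en‑2‑yl)octahydronaphthalen‑2(1H)‑one; isopropenyl equatorial | C=C(C)[C@H]1C(=O)C[C@]2(C)[C@@H](CO)CC[C@](C)(O)[C@H]2C1 | intermediate
9 | tosylhydrazone of 8 at C8 (C=N geometry not defined) | C=C(C)[C@H]1C(=NNS(=O)(=O)c3ccc(C)cc3)C[C@]2(C)[C@@H](CO)CC[C@](C)(O)[C@H]2C1 | intermediate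
10 | N′‑(C8‑alkyl) tosylhydrazide from hydride addition to 9 (C8 configuration not defined; present as its catecholboryl derivatives) | C=C(C)[C@H]1C(NNS(=O)(=O)c3ccc(C)cc3)C[C@]2(C)[C@@H](CO)CC[C@](C)(O)[C@H]2C1 | intermediate
11 | (1S,4S,4aR,7S,8aS)‑4‑(hydroxymethyl)‑1,4a‑dimethyl‑7‑(prop‑1‑en‑2‑yl)decahydronaphthalen‑1‑ol | C=C(C)[C@H]1CC[C@]2(C)[C@@H](CO)CC[C@](C)(O)[C@H]2C1 | intermediate
12 | (1S,4S,4aS,6S,8aS)‑4‑hydroxy‑4,8a‑dimethyl‑6‑(prop‑1‑en‑2‑yl)decahydronaphthalene‑1‑carbaldehyde | C=C(C)[C@H]1CC[C@]2(C)[C@@H](C=O)CC[C@](C)(O)[C@H]2C1 | intermediate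
13 | Knoevenagel adduct of 12 and 4 (alkylidene trione, exocyclic C=C geometry not defined) | C=C(C)[C@H]1CC[C@]2(C)[C@@H](C=C3C(=O)C(C)(C)C(=O)C(C(=O)CC(C)C)=C3O)CC[C@](C)(O)[C@H]2C1 | intermediate
14 | target (name as in step 7); eudesmane numbering 1R,4S,5S,7S,10R | C=C(C)[C@H]1CC[C@]2(C)[C@@H](CC3=C(O)C(C)(C)C(=O)C(C(=O)CC(C)C)=C3O)CC[C@](C)(O)[C@H]2C1 | target

**Step count and risks**
Total steps: 7. Longest linear sequence: 5 (steps 3 to 7, from germacrone).

Most likely to fail, first: step 3, the proposed new step. The acid may protonate C1 directly and give CH2OH‑free eudesmadienones, the C4 cation may lose a proton instead of taking up water, formaldehyde may attack the 4,5‑alkene, and the level and sense of enantioselection are unknown. The fallback uses known reaction types, sets out from germacrone 5 and comes back at 7. Shi epoxidation (fructose‑derived ketone of the required enantiomeric series, KHSO5 as 2KHSO5·KHSO4·K2SO4, K2CO3 buffer, MeCN/dimethoxymethane, 0 °C) gives, after separation from the 4,5‑epoxide, (1S,10S)‑1,10‑epoxygermacrone F1. Dilute acid (TsOH, acetone/H2O) then triggers the epoxide‑initiated transannular cyclisation established for 1(10)‑epoxygermacranes, with inversion at C10, to the 1,4‑diol enone F2. Dess–Martin periodinane oxidises the secondary alcohol to the 1,8‑dione F3. Ph3P=CH2 (from Ph3PCH3Br and KOtBu) methylenates the non‑conjugated C1 ketone to the 1‑methylene enone F4. 9‑BBN followed by H2O2/NaOH hydroborates the exocyclic alkene from the face away from the angular methyl, giving the equatorial CH2OH of 7; any C8 alcohol formed is returned to the enone with MnO2.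

Second: step 4. Deprotonation may occur at C9 instead of the side‑chain methyls, and the β,γ‑enone reconjugates easily. The fallback sets out from 7 and comes back at 8. Soft enolisation and silylation under equilibrating conditions (TMSOTf, Et3N, CH2Cl2, 25 °C) gives the isolable tris(trimethylsilyl) through‑conjugated dienol ether F5. Acetic‑acid‑buffered TBAF in THF at −78 °C then cleaves the three Si–O bonds and protonates the dienolate kinetically at C7 to give 8.

Third: step 5. Hydrazone formation on the hindered, isomerisation‑prone ketone may be slow or may reconjugate the alkene. The fallback sets out from 8 and comes back at 11. NaBH4 in MeOH at −40 °C gives the triol F6 (C8 epimers, both usable). TBSCl/imidazole silylates only the primary alcohol to give silyl ether F7. 1,1′‑Thiocarbonyldiimidazole acylates the secondary alcohol to the imidazolide F8. Bu3SnH/AIBN in toluene at 90 °C (Barton–McCombie) removes the C8 oxygen to give the deoxy silyl ether F9, and TBAF releases 11.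

**Further compounds**
F1 | step 3 | (1S,10S)‑1,10‑epoxygermacra‑4,7(11)‑dien‑8‑one (germacrane numbering, trans epoxide) | C/C1=C\CC(=C(C)C)C(=O)C[C@]2(C)O[C@H]2CC1
F2 | step 3 | (4aS,5S,8S,8aS)‑5,8‑dihydroxy‑5,8a‑dimethyl‑3‑(propan‑2‑ylidene)octahydronaphthalen‑2(1H)‑one | CC(C)=C1C(=O)C[C@]2(C)[C@@H](O)CC[C@](C)(O)[C@H]2C1
F3 | step 3 | (4aS,5S,8aS)‑5‑hydroxy‑5,8a‑dimethyl‑3‑(propan‑2‑ylidene)hexahydronaphthalene‑2,8‑dione | CC(C)=C1C(=O)C[C@]2(C)C(=O)CC[C@](C)(O)[C@H]2C1
F4 | step 3 | (4aS,5S,8aS)‑5‑hydroxy‑5,8a‑dimethyl‑8‑methylidene‑3‑(propan‑2‑ylidene)octahydronaphthalen‑2(1H)‑one | CC(C)=C1C(=O)C[C@]2(C)C(=C)CC[C@](C)(O)[C@H]2C1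
F5 | step 4 | tris(trimethylsilyl) derivative of 7: C8 silyl dienol ether (C7=C8, isopropenyl on C7) with both hydroxyls silylated | C=C(C)C1=C(O[Si](C)(C)C)C[C@]2(C)[C@@H](CO[Si](C)(C)C)CC[C@](C)(O[Si](C)(C)C)[C@H]2C1
F6 | step 5 | C8 alcohol from 8 (triol, C8 configuration not defined) | C=C(C)[C@H]1C(O)C[C@]2(C)[C@@H](CO)CC[C@](C)(O)[C@H]2C1
F7 | step 5 | primary tert‑butyldimethylsilyl ether of F6 | C=C(C)[C@H]1C(O)C[C@]2(C)[C@@H](CO[Si](C)(C)C(C)(C)C)CC[C@](C)(O)[C@H]2C1
F8 | step 5 | C8 O‑(imidazol‑1‑ylthiocarbonyl) derivative of F7 | C=C(C)[C@H]1C(OC(=S)n3ccnc3)C[C@]2(C)[C@@H](CO[Si](C)(C)C(C)(C)C)CC[C@](C)(O)[C@H]2C1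
F9 | step 5 | primary tert‑butyldimethylsilyl ether of 11 | C=C(C)[C@H]1CC[C@]2(C)[C@@H](CO[Si](C)(C)C(C)(C)C)CC[C@](C)(O)[C@H]2C1
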